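## Retrosynthetic overview

1. The C7–C1' bond joins two fully substituted carbons and is never made: it is carried in as the acyl–ring bond of the cyclopentyl bromomethyl ketone 23.
2. Key disconnection: ring B, closed in one SmI2 operation that unites 23 with ring A aldehyde 9 at C5–C6 (Reformatsky-type aldol) and at C7–C8 (Barbier allylation).
3. Enabling feature: C7 is a tertiary carbinol flanked by quaternary C1' and the methylenes C6 and C8, so its ketone enolises only towards C6. C8 sits on C8a, whose trans-diol with C1 is the hydrate of a C8a=C1 alkene, so C8 is an allylic carbon; C5 sits on quaternary C4a, so its aldehyde cannot enolise.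
4. Ring order: ring A (bromonium-relayed epoxide–allene cyclisation) and the cyclopentane (bromonium alkylation of a dioxanone ketene acetal) first, ring B last; then C5 deoxygenation, epoxidation and trans-diaxial hydrolysis.
5. Stereochemistry: three reagent-controlled events (Sharpless epoxidation, Evans aldol, Shi epoxidation); every other centre is relayed by substrate control.

Key step: step 18

Remark: decalin atoms are numbered as in naphthalene (C1 methyl carbinol, C4 CHBr, C4a angular methyl, C7 cyclopentyl carbinol, C8a angular hydroxyl); primed locants are cyclopentane atoms, C1' being bonded to C7.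

## Route

Step 1
Reactants: 1 dehydrolinalyl acetate (3,7-dimethyloct-6-en-1-yn-3-yl acetate, racemic)
Product: 2 3,7-dimethylocta-1,2,6-triene
Conditions: Pd(PPh3)4 (5 mol %), SmI2 (2.5 equiv), i-PrOH, THF, rt
Reagents that add atoms: none
Why: Palladium-catalysed propargylic reduction (Tsuji-type hydrogenolysis with SmI2 as reductant): zerovalent palladium ionises the tertiary propargylic acetate and protonation of the derived organosamarium at the acetylenic terminus should give the 1,1-disubstituted allene.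

Step 2
Reactants: 2 3,7-dimethylocta-1,2,6-triene
Product: 3 (2E)-2,6-dimethylocta-2,6,7-trien-1-ol
Conditions: SeO2 (cat.), t-BuOOH, CH2Cl2, rt
Reagents that add atoms: selenium dioxide O=[Se]=O (oxygen carrier), tert-butyl hydroperoxide CC(C)(C)OO (terminal oxidant)
Why: Selenium dioxide allylic oxidation (ene reaction, then [2,3]-sigmatropic shift) should hydroxylate the E-methyl group of the electron-rich trisubstituted alkene in preference to the allene.

Step 3
Reactants: 3 (2E)-2,6-dimethylocta-2,6,7-trien-1-ol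
Product: 4 [(2R,3R)-2-methyl-3-(3-methylpenta-3,4-dien-1-yl)oxiran-2-yl]methanol
Conditions: Ti(OiPr)4, D-(−)-diethyl tartrate, t-BuOOH, 4 Å sieves, CH2Cl2, −20 °C
Reagents that add atoms: tert-butyl hydroperoxide CC(C)(C)OO
Why: Sharpless asymmetric epoxidation of the allylic alcohol; the tartrate sets both oxirane carbons (future C4 and C4a) by reagent control and the allene is inert.

Step 4
Reactants: 4 [(2R,3R)-2-methyl-3-(3-methylpenta-3,4-dien-1-yl)oxiran-2-yl]methanol
Product: 5 (2R,3S)-3-bromo-2,6-dimethylocta-6,7-diene-1,2-diol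
Conditions: Ti(OiPr)4, Et2NH2Br, CH2Cl2, 0 °C
Reagents that add atoms: diethylammonium bromide CC[NH2+]CC.[Br-]
Why: Titanium-assisted C3-selective SN2 opening of the 2,3-epoxy alcohol by bromide places bromine on the secondary carbon with inversion, which sets the C–Br stereocentre.

Step 5
Reactants: 5 (2R,3S)-3-bromo-2,6-dimethylocta-6,7-diene-1,2-diol
Product: 7 (2R)-2-[(1S)-1-bromo-4-methylhexa-4,5-dien-1-yl]-2-methyloxirane, via tosylate 6 (not isolated)
Conditions: TsCl, pyridine, CH2Cl2, 0 °C; then K2CO3, MeOH, 0 °C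
Reagents that add atoms: none
Why: Selective sulfonylation of the primary alcohol and Williamson-type 3-exo-tet closure by the tertiary alkoxide give the terminal epoxide without touching either stereocentre.

Step 6
Reactants: 7 (2R)-2-[(1S)-1-bromo-4-methylhexa-4,5-dien-1-yl]-2-methyloxirane
Product: 8 [(1R,6S)-6-bromo-2-(chloromethyl)-1,3-dimethylcyclohex-2-en-1-yl]methanol
Conditions: SnCl4 (1.1 equiv), CH2Cl2, −78 °C
Reagents that add atoms: tin tetrachloride Cl[Sn](Cl)(Cl)Cl
Why: Lewis acid epoxide-initiated cation–π cyclisation: the neighbouring bromine opens the activated epoxide to a bromonium ion, the central allene carbon attacks anti to bromine through a chair (Br and CH2O equatorial, methyl axial) and chloride captures the 2-substituted allyl cation at its primary end, so the quaternary centre is relayed from 4 with overall retention.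

Step 7
Reactants: 8 [(1R,6S)-6-bromo-2-(chloromethyl)-1,3-dimethylcyclohex-2-en-1-yl]methanol
Product: 9 (1R,6S)-6-bromo-2-(chloromethyl)-1,3-dimethylcyclohex-2-ene-1-carbaldehyde
Conditions: Dess–Martin periodinane, NaHCO3, CH2Cl2, 0 °C → rt
Reagents that add atoms: none
Why: Dess–Martin oxidation of the neopentyl primary alcohol; the aldehyde cannot epimerise because its α-carbon is quaternary.

Step 8
Reactants: 10 4-methylpent-3-en-1-ol
Product: 11 4-methylpent-3-enal
Conditions: Dess–Martin periodinane, NaHCO3, CH2Cl2, 0 °C; used at once as a cold solution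
Reagents that add atoms: none
Why: Buffered Dess–Martin oxidation should give the β,γ-unsaturated aldehyde without conjugation of the double bond.

Step 9
Reactants: 11 4-methylpent-3-enal; 12 (4R)-4-benzyl-3-propanoyl-1,3-oxazolidin-2-one
Product: 13 (4R)-4-benzyl-3-[(2R,3S)-3-hydroxy-2,6-dimethylhept-5-enoyl]-1,3-oxazolidin-2-one
Conditions: n-Bu2BOTf, i-Pr2NEt, CH2Cl2, −78 → 0 °C; then 11, −78 °C
Reagents that add atoms: none
Why: Evans syn aldol through the Z-boron enolate and a Zimmerman–Traxler chair; the (R)-auxiliary sets the carbinol (future C5') as S.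

Step 10
Reactants: 13 (4R)-4-benzyl-3-[(2R,3S)-3-hydroxy-2,6-dimethylhept-5-enoyl]-1,3-oxazolidin-2-one
Product: 14 (2R,3S)-3-hydroxy-2,6-dimethylhept-5-enoic acid
Conditions: LiOH, H2O2, THF/H2O, 0 °C; Na2SO3; HCl (aq.) to pH 2
Reagents that add atoms: hydrogen peroxide OO
Why: Hydroperoxide cleavage of the imide at the exocyclic carbonyl releases the acid and the auxiliary without retro-aldol.

Step 11
Reactants: 14 (2R,3S)-3-hydroxy-2,6-dimethylhept-5-enoic acid
Product: 15 (5R,6S)-2,2,5-trimethyl-6-(3-methylbut-2-en-1-yl)-1,3-dioxan-4-one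
Conditions: 2-methoxypropene, pyridinium tosylate (cat.), CH2Cl2, 0 °C → rt
Reagents that add atoms: 2-methoxypropene COC(C)=C
Why: Acetalisation of the β-hydroxy acid to the 1,3-dioxan-4-one ties the carbinol oxygen and the carboxyl carbon into a temporary ring that later fixes both the enolisation site and the ring fusion.

Step 12
Reactants: 15 (5R,6S)-2,2,5-trimethyl-6-(3-methylbut-2-en-1-yl)-1,3-dioxan-4-one
Product: 16 (5R,6S)-6-{[(2S)-3,3-dimethyloxiran-2-yl]methyl}-2,2,5-trimethyl-1,3-dioxan-4-one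
Conditions: Shi ketone of the L-series (from L-sorbose, 30 mol %), KHSO5 (as Oxone), K2CO3, Bu4NHSO4, MeCN/dimethoxymethane/H2O, 0 °C
Reagents that add atoms: potassium peroxymonosulfate [K+].[O-]S(=O)(=O)OO
Why: Shi asymmetric epoxidation of the trisubstituted alkene; the dioxirane from the L-series ketone should give the (S)-oxirane by reagent control.

Step 13
Reactants: 16 (5R,6S)-6-{[(2S)-3,3-dimethyloxiran-2-yl]methyl}-2,2,5-trimethyl-1,3-dioxan-4-one
Product: 18 (5R,6S)-6-{(2R)-2-bromo-3-methyl-3-[(trimethylsilyl)oxy]butyl}-2,2,5-trimethyl-1,3-dioxan-4-one, via bromohydrin 17 (not isolated)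
Conditions: Li2NiBr4, THF, 0 °C; aqueous work-up; then Me3SiOTf, 2,6-lutidine, CH2Cl2, −78 °C
Reagents that add atoms: dilithium tetrabromonickelate [Li+].[Li+].[Ni+2].[Br-].[Br-].[Br-].[Br-], trimethylsilyl triflate C[Si](C)(C)OS(=O)(=O)C(F)(F)F
Why: SN2 opening of the trisubstituted epoxide by bromide at its less substituted carbon (inversion) sets the C3' bromide as R, and silylation of the tertiary alcohol blocks re-closure to the epoxide.

Step 14
Reactants: 18 (5R,6S)-6-{(2R)-2-bromo-3-methyl-3-[(trimethylsilyl)oxy]butyl}-2,2,5-trimethyl-1,3-dioxan-4-one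
Product: 20 (4aR,6R,7aS)-6-bromo-2,2,4a,5,5-pentamethylhexahydro-4H-cyclopenta[d][1,3]dioxin-4-one, via silyl ketene acetal 19 (not isolated)
Conditions: LiN(i-Pr)2, Me3SiCl, THF, −78 °C; then Me3SiOTf (20 mol %), CH2Cl2, −78 → −40 °C
Reagents that add atoms: none
Why: SN1-type Mukaiyama tert-alkylation of a silyl ketene acetal: the tertiary silyl ether ionises with bromine participation (bromonium, so the C–Br centre is retained), and the five-membered ring can only fuse cis onto the dioxanone, which places the acyl carbon cis to the ring oxygen at the new quaternary C1'.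

Step 15
Reactants: 20 (4aR,6R,7aS)-6-bromo-2,2,4a,5,5-pentamethylhexahydro-4H-cyclopenta[d][1,3]dioxin-4-one
Product: 21 1-[(1R,3R,5S)-3-bromo-5-hydroxy-1,2,2-trimethylcyclopentyl]ethan-1-one
Conditions: MeLi (3 equiv), Et2O, −78 °C
Reagents that add atoms: methyllithium [Li]C
Why: Acyl substitution: methyllithium adds to the lactone carbonyl, the tetrahedral intermediate expels the acetal oxygen (releasing acetone and the C5' alkoxide), and the ketone flanked by a quaternary carbon should resist a second addition at low temperature.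

Step 16
Reactants: 21 1-[(1R,3R,5S)-3-bromo-5-hydroxy-1,2,2-trimethylcyclopentyl]ethan-1-one
Product: 22 {[(1S,2R,4R)-4-bromo-2,3,3-trimethyl-2-{1-[(triethylsilyl)oxy]ethenyl}cyclopentyl]oxy}triethylsilane
Conditions: Et3SiOTf (2.5 equiv), Et3N, CH2Cl2, 0 °C
Reagents that add atoms: triethylsilyl triflate CC[Si](CC)(CC)OS(=O)(=O)C(F)(F)F
Why: Silylation of the alcohol and soft enolisation of the methyl ketone, which has α-hydrogens only on the methyl group because C1' is quaternary.

Step 17
Reactants: 22 {[(1S,2R,4R)-4-bromo-2,3,3-trimethyl-2-{1-[(triethylsilyl)oxy]ethenyl}cyclopentyl]oxy}triethylsilane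
Product: 23 2-bromo-1-{(1R,3R,5S)-3-bromo-1,2,2-trimethyl-5-[(triethylsilyl)oxy]cyclopentyl}ethan-1-one
Conditions: N-bromosuccinimide, NaHCO3, THF, −78 °C
Reagents that add atoms: N-bromosuccinimide O=C1CCC(=O)N1Br
Why: Electrophilic bromination of the silyl enol ether gives the α-bromo ketone regiospecifically and leaves the secondary silyl ether intact.

Step 18
Reactants: 23 2-bromo-1-{(1R,3R,5S)-3-bromo-1,2,2-trimethyl-5-[(triethylsilyl)oxy]cyclopentyl}ethan-1-one; 9 (1R,6S)-6-bromo-2-(chloromethyl)-1,3-dimethylcyclohex-2-ene-1-carbaldehyde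
Product: 25 (4S,4aR,7S)-4-bromo-7-{(1R,3R,5S)-3-bromo-1,2,2-trimethyl-5-[(triethylsilyl)oxy]cyclopentyl}-1,4a-dimethyl-2,3,4,4a,5,6,7,8-octahydronaphthalene-5,7-diol (C5 epimers), via samarium aldolate 24 (not isolated)
Conditions: SmI2 (5 equiv), THF, −78 °C; then NiI2 (2 mol %), −78 °C → rt
Reagents that add atoms: none
Why: Proposed new method: SmI2 first reduces the α-bromo ketone of 23, the most easily reduced carbon–halogen bond, to a samarium enolate that adds 1,2 to the non-enolisable aldehyde of 9 (Reformatsky-type aldol, C5–C6) to give aldolate 24; on warming with catalytic NiI2 the allylic chloride is reduced next, and the allylsamarium adds through its unsubstituted end C8 to the C7 ketone held by the neighbouring samarium alkoxide (Barbier allylation, C7–C8), while the two neopentyl secondary bromides are reduced far more slowly. The closest known chemistry is the samarium Reformatsky reaction and the intramolecular samarium Barbier allylation, each established and known to be run in sequence in one flask; their union as an intermolecular [4+2] annulation is new. Ring B closes by a 6-exo-trig addition to the carbonyl group through a chair in which the allyl unit C8–C8a=C1 belongs to ring A. C7 is set by substrate control: the very large cyclopentyl group takes the equatorial position and the samarium-bound oxygen the axial one, anti to the axial C4a methyl group, which is the target configuration; the C5 carbinol forms as an epimer mixture and is erased in steps 19 to 21. The selectivities needed are all secured by fully substituted carbons: C1' allows enolate formation only at C6, C4a makes the aldehyde non-enolisable, and attack through C1 of the allyl unit would have to join two fully substituted carbons, so the bond forms at C8 and leaves the C8a=C1 alkene for the diol.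

Step 19
Reactants: 25 (4S,4aR,7S)-4-bromo-7-{(1R,3R,5S)-3-bromo-1,2,2-trimethyl-5-[(triethylsilyl)oxy]cyclopentyl}-1,4a-dimethyl-2,3,4,4a,5,6,7,8-octahydronaphthalene-5,7-diol
Product: 26 (4S,4aR,7S)-4-bromo-7-{(1R,3R,5S)-3-bromo-1,2,2-trimethyl-5-[(triethylsilyl)oxy]cyclopentyl}-7-hydroxy-1,4a-dimethyl-3,4,4a,6,7,8-hexahydronaphthalen-5(2H)-one
Conditions: Dess–Martin periodinane, NaHCO3, CH2Cl2, 0 °C
Reagents that add atoms: none
Why: Dess–Martin oxidation of the only secondary alcohol makes both C5 epimers converge on one ketone; the tertiary C7 alcohol is untouched.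

Step 20
Reactants: 26 (4S,4aR,7S)-4-bromo-7-{(1R,3R,5S)-3-bromo-1,2,2-trimethyl-5-[(triethylsilyl)oxy]cyclopentyl}-7-hydroxy-1,4a-dimethyl-3,4,4a,6,7,8-hexahydronaphthalen-5(2H)-one
Product: 27 4-methylbenzenesulfonohydrazone of ketone 26 at C5
Conditions: TsNHNH2, THF, 50 °C
Reagents that add atoms: 4-methylbenzenesulfonohydrazide Cc1ccc(cc1)S(=O)(=O)NN
Why: Condensation of the C5 ketone, the only carbonyl group present, to the tosylhydrazone under neutral conditions that avoid dehydration of the β-hydroxy ketone.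

Step 21
Reactants: 27 4-methylbenzenesulfonohydrazone of ketone 26 at C5
Product: 28 (4S,4aS,7R)-4-bromo-7-{(1R,3R,5S)-3-bromo-1,2,2-trimethyl-5-[(triethylsilyl)oxy]cyclopentyl}-1,4a-dimethyl-2,3,4,4a,5,6,7,8-octahydronaphthalen-7-ol
Conditions: catecholborane, CHCl3, 0 °C; then NaOAc·3H2O, reflux
Reagents that add atoms: none
Why: Caglioti-type reduction of the tosylhydrazone with catecholborane (hydride to C=N, then loss of sulfinate and N2) turns C5 into a methylene without radicals or strong base, so both alkyl bromides and the alkene survive.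

Step 22
Reactants: 28 (4S,4aS,7R)-4-bromo-7-{(1R,3R,5S)-3-bromo-1,2,2-trimethyl-5-[(triethylsilyl)oxy]cyclopentyl}-1,4a-dimethyl-2,3,4,4a,5,6,7,8-octahydronaphthalen-7-ol
Product: 29 (1S,4S,4aS,7R,8aR)-4-bromo-7-{(1R,3R,5S)-3-bromo-1,2,2-trimethyl-5-[(triethylsilyl)oxy]cyclopentyl}-1,8a-epoxy-1,4a-dimethyldecahydronaphthalen-7-ol
Conditions: m-CPBA, NaHCO3, CH2Cl2, 0 °C
Reagents that add atoms: 3-chloroperoxybenzoic acid OOC(=O)c1cccc(Cl)c1
Why: Prilezhaev epoxidation of the tetrasubstituted alkene on the face anti to the axial C4a methyl group and syn to the axial homoallylic C7 hydroxyl (Henbest delivery) sets the C8a oxygen.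

Step 23
Reactants: 29 (1S,4S,4aS,7R,8aR)-4-bromo-7-{(1R,3R,5S)-3-bromo-1,2,2-trimethyl-5-[(triethylsilyl)oxy]cyclopentyl}-1,8a-epoxy-1,4a-dimethyldecahydronaphthalen-7-ol
Product: 30 neoirietetraol, (1R,4S,4aS,7R,8aR)-4-bromo-7-[(1R,3R,5S)-3-bromo-5-hydroxy-1,2,2-trimethylcyclopentyl]-1,4a-dimethyldecahydronaphthalene-1,7,8a-triol
Conditions: HClO4 (aq., 5 %), THF, 0 °C → rt
Reagents that add atoms: water O
Why: Acid-catalysed epoxide hydrolysis by the Fürst–Plattner rule: water attacks C1 (the carbon that is not neopentyl) from the face anti to the oxirane to give the trans-diaxial C1/C8a diol with inversion at C1, and the acid-labile triethylsilyl ether is cleaved in the same operation.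

## Compound list

1 | dehydrolinalyl acetate (3,7-dimethyloct-6-en-1-yn-3-yl acetate, racemic) | CC(=O)OC(C)(C#C)CCC=C(C)C | starting material
2 | 3,7-dimethylocta-1,2,6-triene | C=C=C(C)CCC=C(C)C | intermediate
3 | (2E)-2,6-dimethylocta-2,6,7-trien-1-ol | OC/C(C)=C/CCC(C)=C=C | intermediate
4 | [(2R,3R)-2-methyl-3-(3-methylpenta-3,4-dien-1-yl)oxiran-2-yl]methanol | C=C=C(C)CC[C@H]1O[C@]1(C)CO | intermediate
5 | (2R,3S)-3-bromo-2,6-dimethylocta-6,7-diene-1,2-diol | C=C=C(C)CC[C@H](Br)[C@](C)(O)CO | intermediate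
6 | (2R,3S)-3-bromo-2-hydroxy-2,6-dimethylocta-6,7-dien-1-yl 4-methylbenzenesulfonate (not isolated) | C=C=C(C)CC[C@H](Br)[C@](C)(O)COS(=O)(=O)c1ccc(C)cc1 | intermediate
7 | (2R)-2-[(1S)-1-bromo-4-methylhexa-4,5-dien-1-yl]-2-methyloxirane | C=C=C(C)CC[C@H](Br)[C@@]1(C)CO1 | intermediate
8 | [(1R,6S)-6-bromo-2-(chloromethyl)-1,3-dimethylcyclohex-2-en-1-yl]methanol | OC[C@]1(C)[C@@H](Br)CCC(C)=C1CCl | intermediate
9 | (1R,6S)-6-bromo-2-(chloromethyl)-1,3-dimethylcyclohex-2-ene-1-carbaldehyde | O=C[C@]1(C)[C@@H](Br)CCC(C)=C1CCl | intermediate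
10 | 4-methylpent-3-en-1-ol | CC(C)=CCCO | starting material
11 | 4-methylpent-3-enal | CC(C)=CCC=O | intermediate
12 | (4R)-4-benzyl-3-propanoyl-1,3-oxazolidin-2-one | CCC(=O)N1[C@H](Cc2ccccc2)COC1=O | starting material
13 | (4R)-4-benzyl-3-[(2R,3S)-3-hydroxy-2,6-dimethylhept-5-enoyl]-1,3-oxazolidin-2-one | CC(C)=CC[C@H](O)[C@@H](C)C(=O)N1[C@H](Cc2ccccc2)COC1=O | intermediate
14 | (2R,3S)-3-hydroxy-2,6-dimethylhept-5-enoic acid | CC(C)=CC[C@H](O)[C@@H](C)C(O)=O | intermediate
15 | (5R,6S)-2,2,5-trimethyl-6-(3-methylbut-2-en-1-yl)-1,3-dioxan-4-one | CC(C)=CC[C@H](OC(C)(C)OC1=O)[C@H]1C | intermediate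
16 | (5R,6S)-6-{[(2S)-3,3-dimethyloxiran-2-yl]methyl}-2,2,5-trimethyl-1,3-dioxan-4-one | CC1(C)O[C@H]1C[C@H](OC(C)(C)OC2=O)[C@H]2C | intermediate
17 | (5R,6S)-6-[(2R)-2-bromo-3-hydroxy-3-methylbutyl]-2,2,5-trimethyl-1,3-dioxan-4-one (not isolated) | CC(C)(O)[C@H](Br)C[C@H](OC(C)(C)OC1=O)[C@H]1C | intermediate
18 | (5R,6S)-6-{(2R)-2-bromo-3-methyl-3-[(trimethylsilyl)oxy]butyl}-2,2,5-trimethyl-1,3-dioxan-4-one | CC(C)(O[Si](C)(C)C)[C@H](Br)C[C@H](OC(C)(C)OC1=O)[C@H]1C | intermediate
19 | {[(6S)-6-{(2R)-2-bromo-3-methyl-3-[(trimethylsilyl)oxy]butyl}-2,2,5-trimethyl-6H-1,3-dioxin-4-yl]oxy}trimethylsilane (not isolated) | CC(C)(O[Si](C)(C)C)[C@H](Br)C[C@@H]1OC(C)(C)OC(O[Si](C)(C)C)=C1C | intermediate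
20 | (4aR,6R,7aS)-6-bromo-2,2,4a,5,5-pentamethylhexahydro-4H-cyclopenta[d][1,3]dioxin-4-one | CC1(C)[C@H](Br)C[C@H]2[C@]1(C)C(=O)OC(C)(C)O2 | intermediate
21 | 1-[(1R,3R,5S)-3-bromo-5-hydroxy-1,2,2-trimethylcyclopentyl]ethan-1-one | CC1(C)[C@H](Br)C[C@H](O)[C@]1(C)C(C)=O | intermediate
22 | {[(1S,2R,4R)-4-bromo-2,3,3-trimethyl-2-{1-[(triethylsilyl)oxy]ethenyl}cyclopentyl]oxy}triethylsilane | CC1(C)[C@H](Br)C[C@H](O[Si](CC)(CC)CC)[C@]1(C)C(=C)O[Si](CC)(CC)CC | intermediate
23 | 2-bromo-1-{(1R,3R,5S)-3-bromo-1,2,2-trimethyl-5-[(triethylsilyl)oxy]cyclopentyl}ethan-1-one | CC1(C)[C@H](Br)C[C@H](O[Si](CC)(CC)CC)[C@]1(C)C(=O)CBr | intermediate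
24 | diiodosamarium alkoxide of the aldol between 23 and 9 (open-chain β-oxido ketone, carbinol epimers; not isolated) | CC1(C)[C@H](Br)C[C@H](O[Si](CC)(CC)CC)[C@]1(C)C(=O)CC(O[Sm](I)I)[C@]1(C)[C@@H](Br)CCC(C)=C1CCl | intermediate
25 | (4S,4aR,7S)-4-bromo-7-{(1R,3R,5S)-3-bromo-1,2,2-trimethyl-5-[(triethylsilyl)oxy]cyclopentyl}-1,4a-dimethyl-2,3,4,4a,5,6,7,8-octahydronaphthalene-5,7-diol (C5 epimers) | CC1(C)[C@H](Br)C[C@H](O[Si](CC)(CC)CC)[C@]1(C)[C@@]1(O)CC(O)[C@]2(C)[C@@H](Br)CCC(C)=C2C1 | intermediate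
26 | (4S,4aR,7S)-4-bromo-7-{(1R,3R,5S)-3-bromo-1,2,2-trimethyl-5-[(triethylsilyl)oxy]cyclopentyl}-7-hydroxy-1,4a-dimethyl-3,4,4a,6,7,8-hexahydronaphthalen-5(2H)-one | CC1(C)[C@H](Br)C[C@H](O[Si](CC)(CC)CC)[C@]1(C)[C@@]1(O)CC(=O)[C@]2(C)[C@@H](Br)CCC(C)=C2C1 | intermediate
27 | 4-methylbenzenesulfonohydrazone of ketone 26 at C5 | CC1(C)[C@H](Br)C[C@H](O[Si](CC)(CC)CC)[C@]1(C)[C@@]1(O)CC(=NNS(=O)(=O)c3ccc(C)cc3)[C@]2(C)[C@@H](Br)CCC(C)=C2C1 | intermediate
28 | (4S,4aS,7R)-4-bromo-7-{(1R,3R,5S)-3-bromo-1,2,2-trimethyl-5-[(triethylsilyl)oxy]cyclopentyl}-1,4a-dimethyl-2,3,4,4a,5,6,7,8-octahydronaphthalen-7-ol | CC1(C)[C@H](Br)C[C@H](O[Si](CC)(CC)CC)[C@]1(C)[C@@]1(O)CC[C@]2(C)[C@@H](Br)CCC(C)=C2C1 | intermediate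
29 | (1S,4S,4aS,7R,8aR)-4-bromo-7-{(1R,3R,5S)-3-bromo-1,2,2-trimethyl-5-[(triethylsilyl)oxy]cyclopentyl}-1,8a-epoxy-1,4a-dimethyldecahydronaphthalen-7-ol | CC1(C)[C@H](Br)C[C@H](O[Si](CC)(CC)CC)[C@]1(C)[C@@]1(O)CC[C@]2(C)[C@@H](Br)CC[C@]3(C)O[C@]23C1 | intermediate
30 | neoirietetraol, (1R,4S,4aS,7R,8aR)-4-bromo-7-[(1R,3R,5S)-3-bromo-5-hydroxy-1,2,2-trimethylcyclopentyl]-1,4a-dimethyldecahydronaphthalene-1,7,8a-triol | CC1(C)[C@H](Br)C[C@H](O)[C@]1(C)[C@@]1(O)CC[C@]2(C)[C@@H](Br)CC[C@@](C)(O)[C@@]2(O)C1 | target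

## Step count and risks

Total step count: 23. Longest linear sequence: 16 steps (steps 8 to 23).

Most likely to fail, step 18 (labelled). The C7 ketone of the aldolate may be reduced to a ketyl, or aldehyde 9 may undergo pinacol coupling, before the allylsamarium forms; the secondary bromides may begin to be reduced on warming. The fallback uses known reactions one at a time and sets out from 22 and 9. A BF3·OEt2-mediated Mukaiyama aldol of silyl enol ether 22 with aldehyde 9 should give the open-chain β-hydroxy ketone F1, which is isolated. Zinc dust in THF/aqueous NH4Cl then generates the allylzinc from the allylic chloride, and intramolecular Barbier allylation of the C7 ketone through C8 closes ring B; the route is rejoined at 25.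

Step 6. The Lewis acid–epoxide complex may collapse by a 1,2-hydride shift (Meinwald rearrangement) or by chloride opening before the bromonium ion is intercepted by the allene. The fallback removes the epoxide and sets out from bromo diol 5. Silylation of the primary alcohol (t-BuPh2SiCl, imidazole) gives the silyl ether F2. Direct ionisation of its tertiary alcohol (SnCl4, CH2Cl2/hexafluoroisopropanol, −40 °C), again with bromine participation, should deliver the cyclised silyl ether F3. Bu4NF returns the route to 8.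

Step 14. The bromonium ion may lose a proton (elimination to an isopropenyl group), or the silyl triflate may ionise the acetal, faster than the ketene acetal attacks. The fallback moves the C–Br bond formation after the ring closure and sets out from epoxide 16. LiN(i-Pr)2/Me3SiCl gives the silyl ketene acetal F4, which is not isolated. BF3·OEt2 then triggers a Lewis acid epoxide-opening cyclisation terminated by the ketene acetal, giving the bicyclic alcohol F5 with the carbinol configuration of the epoxide retained. Triflation (Tf2O, pyridine) gives the triflate F6, and SN2 displacement with Bu4NBr in toluene inverts that centre to rejoin the route at 20.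

## Further compounds

F1 | step 18 | 3-[(1R,6S)-6-bromo-2-(chloromethyl)-1,3-dimethylcyclohex-2-en-1-yl]-1-{(1R,3R,5S)-3-bromo-1,2,2-trimethyl-5-[(triethylsilyl)oxy]cyclopentyl}-3-hydroxypropan-1-one (carbinol epimers) | CC1(C)[C@H](Br)C[C@H](O[Si](CC)(CC)CC)[C@]1(C)C(=O)CC(O)[C@]1(C)[C@@H](Br)CCC(C)=C1CCl
F2 | step 6 | (2R,3S)-3-bromo-1-{[tert-butyl(diphenyl)silyl]oxy}-2,6-dimethylocta-6,7-dien-2-ol | C=C=C(C)CC[C@H](Br)[C@](C)(O)CO[Si](c1ccccc1)(c1ccccc1)C(C)(C)C
F3 | step 6 | {[(1R,6S)-6-bromo-2-(chloromethyl)-1,3-dimethylcyclohex-2-en-1-yl]methoxy}(tert-butyl)diphenylsilane | CC(C)(C)[Si](OC[C@]1(C)[C@@H](Br)CCC(C)=C1CCl)(c1ccccc1)c1ccccc1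
F4 | step 14 | {[(6S)-6-{[(2S)-3,3-dimethyloxiran-2-yl]methyl}-2,2,5-trimethyl-6H-1,3-dioxin-4-yl]oxy}trimethylsilane | CC1(C)O[C@H]1C[C@@H]2OC(C)(C)OC(O[Si](C)(C)C)=C2C
F5 | step 14 | (4aR,6S,7aS)-6-hydroxy-2,2,4a,5,5-pentamethylhexahydro-4H-cyclopenta[d][1,3]dioxin-4-one | CC1(C)[C@@H](O)C[C@H]2[C@]1(C)C(=O)OC(C)(C)O2
F6 | step 14 | (4aR,6S,7aS)-2,2,4a,5,5-pentamethyl-4-oxohexahydro-4H-cyclopenta[d][1,3]dioxin-6-yl trifluoromethanesulfonate | CC1(C)[C@@H](OS(=O)(=O)C(F)(F)F)C[C@H]2[C@]1(C)C(=O)OC(C)(C)O2
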